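## Structural features

The target is pentacyclic. A (Z)-3-butylidene-4,5,6,7-tetrahydrophthalide (C1, O2, C3, C3a, C4–C7, C7a; butylidene C8–C11; butenolide fused to a cyclohexene at C3a=C7a) and a benzo-fused spiro-γ-lactone (C1', O2', C3', C3a'–C7a'; propyl C9'–C11' on C8') are joined through the cyclobutane C6–C7–C3'–C8'. The molecule is thus formally the crossed [2+2] dimer of (Z)-ligustilide (C6=C7) and (Z)-3-butylidenephthalide (C3'=C8'); these phthalide locants are used throughout.

The four stereocentres are contiguous and all lie on the four-membered ring: C6 (S), C7 (R), C8' (R) and the fully substituted spiro carbon C3' (R), which carries O2', the aryl carbon C3a', C7 and C8'. The cyclohexene is cis-fused to the cyclobutane; C5, C7a, the propyl group on C8' and O2' sit on one face of the cyclobutane, and C3a' and the three ring hydrogens on the other (convex) face.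

The (Z)-γ-alkylidene butenolide is an enol lactone, sensitive to nucleophiles and base, and in any C3' ketone precursor the concave propyl centre C8' is epimerisable. The real difficulty is the tetrasubstituted cyclobutane with a spiro quaternary centre flanked by three tertiary centres, whose absolute configuration must be set although no stereocentre lies outside the four-membered ring.

The key step exploits the fact that the cyclobutane shares its C6–C7 edge with the cyclohexene. Cutting C6–C7 together with the opposite edge C3'–C8' (the two bonds a dimerisation does not form) opens both carbocycles at once. It leaves C3' as a ketene-type carbon on a C7 methylene arm of a monocyclic butenolide, and C6=C8' as a plain (Z)-alkene in the side chain on C3a.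

## Logic of the disconnections

22 to 18 and 19. The bonds C3'–C3a' (aryl to spiro carbon) and O2'–C1' (lactone acyl–oxygen) are cut, so that C3' becomes the carbonyl carbon of 18 and the whole benzoate unit comes from 19. The fully substituted carbon is thus made last by union of two fragments, and 18 loses the spiro centre and the arene. The forward step needs an aryl metal that adds to the cyclobutanone faster than to the enol lactone, from the convex face, and without epimerising C8'.

18 to 15 (key disconnection). The bonds C6–C7 and C3'–C8' are cut. In one sentence: an auxiliary-controlled intramolecular keteniminium–alkene [2+2] cycloaddition of 15 closes the cyclohexene and the cyclobutane together. The tricyclic 18 with three stereocentres goes back to a monocyclic butenolide whose only stereocentres are those of the auxiliary. The forward step needs C3' at the ketene oxidation level (amide of 15), a (Z)-C6=C8' alkene, the fused rather than the crossed mode of addition, and facial control by the C2-symmetric amine.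

15 to 13. The bond O2–C3 is cut (5-exo-dig lactonisation of an enynoic acid). The butenolide goes back to an acyclic enynoate. The forward step needs C1 and the alkynyl carbon C3 cis on C7a=C3a, and anti addition across the alkyne to give the (Z)-ylidene.

13 to 11 and 12. The sp–sp2 bond C3–C3a is cut (alkenyl triflate plus terminal alkyne). The forward step must retain the alkene geometry.

11 to 9. The C3a–O bond of the enol triflate is traced back to the ketone of a β-keto ester. The forward step must give the Z enol derivative (triflate cis to the ester).

9 to 5 and 8. The bond C7a–C7 is cut (alkylation of the β-keto ester). 8 brings C7, C3' and the auxiliary in one piece, so no later differentiation of two carboxyl groups is needed.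

8 to 6 and 7. The amide bond N–C3' is cut.

5 to 3 and 2, and 2 to 1. The bond C4–C5 is cut (γ-alkylation of the dianion of 3 with the allylic bromide 2, which is made from 1). The forward steps must keep the Z geometry of C6=C8'.

## Other disconnections considered

Alternative 1: the first idea. Cut C7–C3' and C6–C8', i.e. the biomimetic crossed [2+2] photocycloaddition of (Z)-ligustilide A1 with (Z)-3-butylidenephthalide A2. A1 offers three alkenes and a diene, so homo-dimers ([4+2] and [2+2]) must compete with the crossed adduct. Nothing in either partner biases head-to-head against head-to-tail union or fixes which face of C3'=C8' meets the ring. A triplet biradical pathway allows rotation at C3'/C8' before closure. There is no handle for absolute configuration, so the product could only be racemic. The route is short but its key step has no defensible selectivity.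

Alternative 2: the same two bonds, but with C3' as a ketene carbon. Intermolecular [2+2] of propylketene A3 with cyclohexa-1,3-diene A4 would give the endo-propyl cyclobutanone A5; aryl addition and annulation of the butenolide onto the six-membered ring would follow. Regiochemistry (carbonyl carbon to the diene terminus) and endo-propyl selectivity are reasonable. However, the remaining alkene of A5 lies at C4=C5 and would have to be transposed and oxidised to install C1, C3 and C3a=C7a. That is five to six further steps on an epimerisable cyclobutanone. A3 and A4 are achiral, so absolute control would need a resolution. The plan also forms the same bonds as Alternative 1 and does not use the ring-fusion feature; the chosen route is shorter and sets the absolute configuration in the ring-forming event.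

Alternative 3: the same cut as the chosen plan (C6–C7 and C3'–C8'), but by a thermal 8π-conrotatory/6π-disrotatory electrocyclisation cascade of tetraene A6 (alkenes C3'=C7, C7a=C3a, C4=C5, C6=C8'). This would give the bicyclo[4.2.0]octadiene A7 (4,5-didehydro-22), followed by selective reduction of C4=C5. Conrotation with O2' inside and C3a' outside would give the correct cis relation of propyl and O2'. The 6π closure, however, can place either the propyl/O2' pair or the aryl/H pair on the concave face without a clear bias. Nothing controls the absolute configuration. A6 needs a (Z,Z,E)-polyene built on a bis-ylidene lactone. The final reduction must distinguish C4=C5 from two other alkenes. The chosen plan forms the same two bonds from a robust precursor under auxiliary control.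

Key step: step 8

Assumptions:
- The route is written for whichever enantiomer of the auxiliary blocks the approach that would lead to the (6R,7S,8'S) series. The sense of induction is not derived here and must be checked on the first batch of 18; both enantiomers of 7 are commercially available.
- Conjugate bases that only await aqueous quench are not numbered apart from their neutral forms.

## Steps

Step 1
Reactants: 1 (Z)-hex-2-en-1-ol
Product: 2 (Z)-1-bromohex-2-ene
Conditions: PBr3 (0.4 equiv), pyridine (cat.), Et2O, −10 °C
Reagents that add atoms: phosphorus tribromide, BrP(Br)Br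
Why: Activation of the primary allylic alcohol as a phosphite and SN2 displacement by bromide at low temperature (PBr3 bromination) should leave the cis alkene and its position untouched; no stereocentre is formed.

Step 2
Reactants: 3 tert-butyl acetoacetate; 2 (Z)-1-bromohex-2-ene
Product: 5 tert-butyl (6Z)-3-oxodec-6-enoate, via acetoacetate dianion 4 (not isolated)
Conditions: NaH, THF, 0 °C; n-BuLi, 0 °C; then 2, 0 °C → rt; aq. NH4Cl
Reagents that add atoms: none
Why: Weiler dianion alkylation: the more basic terminal carbanion of 4 displaces the primary allylic bromide by SN2 and joins C4 to C5 without touching the Z alkene (the future C6=C8'); the β-keto ester returns on quench.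

Step 3
Reactants: 6 bromoacetyl bromide; 7 trans-2,5-dimethylpyrrolidine (the enantiomer that later furnishes the (6S,7R,8'R) cycloadduct)
Product: 8 2-bromo-1-(trans-2,5-dimethylpyrrolidin-1-yl)ethan-1-one
Conditions: Et3N, CH2Cl2, −78 → 0 °C
Reagents that add atoms: none
Why: N-Acylation of the secondary amine by the acyl bromide is much faster than SN2 at the α-bromide at low temperature (Schotten–Baumann-type amide formation); the two auxiliary stereocentres are not involved.

Step 4
Reactants: 5 tert-butyl (6Z)-3-oxodec-6-enoate; 8 2-bromo-1-(trans-2,5-dimethylpyrrolidin-1-yl)ethan-1-one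
Product: 9 tert-butyl (6Z)-2-[2-(trans-2,5-dimethylpyrrolidin-1-yl)-2-oxoethyl]-3-oxodec-6-enoate (both C-2 epimers)
Conditions: K2CO3, NaI (cat.), acetone, 50 °C
Reagents that add atoms: none
Why: C-Alkylation of the β-keto ester enolate with the α-halo amide (SN2 with iodide catalysis) forms the C7a–C7 bond; the new C-2 stereocentre is uncontrolled but is destroyed in step 5.

Step 5
Reactants: 9 tert-butyl (6Z)-2-[2-(trans-2,5-dimethylpyrrolidin-1-yl)-2-oxoethyl]-3-oxodec-6-enoate
Product: 11 tert-butyl (2Z,6Z)-2-[2-(trans-2,5-dimethylpyrrolidin-1-yl)-2-oxoethyl]-3-{[(trifluoromethyl)sulfonyl]oxy}deca-2,6-dienoate, via sodium enolate 10 (not isolated)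
Conditions: NaH, THF, 0 °C; PhNTf2, 0 °C → rt; aq. NH4Cl
Reagents that add atoms: N-phenylbis(trifluoromethanesulfonimide), O=S(=O)(N(c1ccccc1)S(=O)(=O)C(F)(F)F)C(F)(F)F
Why: The sodium enolate is held in the chelated Z form by the ester carbonyl, so O-sulfonylation should give the (2Z)-enol triflate with OTf cis to the ester (stereoselective enol triflation of a 2-substituted β-keto ester); PhNTf2 is chosen because it does not activate the tertiary amide as Tf2O would.

Step 6
Reactants: 11 tert-butyl (2Z,6Z)-2-[2-(trans-2,5-dimethylpyrrolidin-1-yl)-2-oxoethyl]-3-{[(trifluoromethyl)sulfonyl]oxy}deca-2,6-dienoate; 12 pent-1-yne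
Product: 13 tert-butyl (2Z,6Z)-2-[2-(trans-2,5-dimethylpyrrolidin-1-yl)-2-oxoethyl]-3-(pent-1-yn-1-yl)deca-2,6-dienoate
Conditions: PdCl2(PPh3)2 (5 mol%), CuI (10 mol%), Et3N, THF, rt
Reagents that add atoms: none
Why: Sonogashira coupling of the electron-poor alkenyl triflate with the terminal alkyne proceeds with retention of alkene geometry and places the alkynyl carbon C3 cis to the ester carbon C1; the isolated Z alkene and the amide are inert.

Step 7
Reactants: 13 tert-butyl (2Z,6Z)-2-[2-(trans-2,5-dimethylpyrrolidin-1-yl)-2-oxoethyl]-3-(pent-1-yn-1-yl)deca-2,6-dienoate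
Product: 15 2-{(5Z)-5-butylidene-4-[(3Z)-hept-3-en-1-yl]-2-oxo-2,5-dihydrofuran-3-yl}-1-(trans-2,5-dimethylpyrrolidin-1-yl)ethan-1-one, via enynoic acid 14 (not isolated)
Conditions: TFA, CH2Cl2, 0 °C → rt; evaporate; AgNO3 (10 mol%), acetone, rt, dark
Reagents that add atoms: none
Why: Acidolysis of the tert-butyl ester (loss of isobutene) frees acid 14; Ag(I) activation of the alkyne then triggers anti 5-exo-dig attack of the cis carboxylate (O2 to C3) and protodeargentation with retention, which should give the (Z)-alkylidene butenolide (silver-catalysed lactonisation of a (Z)-2-en-4-ynoic acid).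

Step 8
Reactants: 15 2-{(5Z)-5-butylidene-4-[(3Z)-hept-3-en-1-yl]-2-oxo-2,5-dihydrofuran-3-yl}-1-(trans-2,5-dimethylpyrrolidin-1-yl)ethan-1-one
Product: 18 (6S,7R,8'R)-cyclobutanone [(Z)-3-butylidene-4,5,6,7-tetrahydrophthalide with the ring C6–C7–C3'(=O)–C8'(propyl) cis-fused at C6–C7; propyl syn to C5], via keteniminium triflate 16 (not isolated), via cyclobutaniminium triflate 17 (not isolated)
Conditions: Tf2O (1.2 equiv), 2,6-di-tert-butyl-4-methylpyridine (1.5 equiv), ClCH2CH2Cl (0.01 M), 0 → 80 °C; then aq. NaHCO3, CH2Cl2, rt
Reagents that add atoms: water, O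
Why: Tf2O should O-sulfonylate the tertiary amide of 15 selectively (the enol lactone carbonyl is far less nucleophilic) and the hindered pyridine removes the doubly activated C7–H to give vinyl-keteniminium 16, the reaction type being the Ghosez intramolecular keteniminium–alkene [2+2] cycloaddition with a C2-symmetric pyrrolidine auxiliary. The electrophilic central carbon C3' bonds to C8' of the (Z)-alkene while the enamine-type carbon C7 closes onto C6, in an asynchronous but stereospecific process that is suprafacial on the alkene. Two rings close at once: the cyclobutane (C3'–C8' and C7–C6) and, through C7–C6, the cyclohexene as a six-membered fused closure across the rigid cis C7a=C3a tether; the crossed mode (C3'–C6 and C7–C8') would need a seven-membered bridged bicyclo[4.1.1] arrangement and has no cation-stabilising bias because both alkene carbons are secondary. C6 and C8' keep the Z geometry of the alkene, so C5 and the propyl group end cis on the cyclobutane. C7 is set cis to C6 because the four-atom tether only allows the cis-fused bicyclo[4.2.0] transition state. The absolute sense at all three centres is decided by which lobe of the C3'=C7 π bond the folded alkene uses, and the 2- and 5-methyl groups of the auxiliary, which flank these lobes in a C2-symmetric and therefore single-geometry keteniminium, should block one of them. The exocyclic C3=C8 enol-lactone alkene cannot compete, because bonding of C3' and C7 to it would give a bicyclo[2.2.0] or bicyclo[2.1.1] skeleton containing the butenolide alkene. Bicarbonate hydrolysis of 17 releases 18 and the auxiliary; enamine formation towards the more acidic allylic C7–H (which only returns the cis-fused isomer) is preferred over that towards C8', which should protect the concave propyl centre from epimerisation.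

Step 9
Reactants: 18 (6S,7R,8'R)-cyclobutanone; 19 methyl 2-iodobenzoate
Product: 22 target CNP0248594.2 [(3Z,6S,7R,3'R,8'R); cyclobutane C6–C7–C3'–C8' joining the (Z)-3-butylidene-4,5,6,7-tetrahydrophthalide to the spiro-phthalide at C3'], via arylmagnesium chloride 20 (not isolated), via hydroxy ester 21 (not isolated)
Conditions: 19, iPrMgCl·LiCl, THF, −40 °C; LaCl3·2LiCl, then 18, −78 °C; AcOH, −78 °C; then PPTS (cat.), CH2Cl2, rt
Reagents that add atoms: none
Why: Iodine–magnesium exchange gives the ester-bearing aryl Grignard reagent 20 (Knochel-type functionalised Grignard), which at −78 °C with the lanthanum salt should add to the strained cyclobutanone rather than to the enol lactone or its own ester, and without enolisation. Attack comes from the convex face, anti to the six-membered ring and to the concave propyl group, so C3a' ends anti and O2' syn to the ring (3'R). Cold protic quench gives 21, and mild acid closes the five-membered lactone onto the ortho ester with loss of methanol, so the enol lactone never meets an alkoxide at ambient temperature.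

## Compound list

1 | (Z)-hex-2-en-1-ol | CCC/C=C\CO | starting material
2 | (Z)-1-bromohex-2-ene | CCC/C=C\CBr | intermediate
3 | tert-butyl acetoacetate (tert-butyl 3-oxobutanoate) | CC(=O)CC(=O)OC(C)(C)C | starting material
4 | sodium lithium dianion (1,3-dienolate) of 3 | C=C([O-])C=C([O-])OC(C)(C)C.[Na+].[Li+] | intermediate
5 | tert-butyl (6Z)-3-oxodec-6-enoate | CCC/C=C\CCC(=O)CC(=O)OC(C)(C)C | intermediate
6 | bromoacetyl bromide | BrCC(Br)=O | starting material
7 | trans-2,5-dimethylpyrrolidine (one enantiomer; its configuration is not encoded in the SMILES, here or in the compounds that carry it) | CC1CCC(C)N1 | starting material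
8 | 2-bromo-1-(trans-2,5-dimethylpyrrolidin-1-yl)ethan-1-one | BrCC(=O)N1C(C)CCC1C | intermediate
9 | tert-butyl (6Z)-2-[2-(trans-2,5-dimethylpyrrolidin-1-yl)-2-oxoethyl]-3-oxodec-6-enoate (C-2 epimers) | CCC/C=C\CCC(=O)C(CC(=O)N1C(C)CCC1C)C(=O)OC(C)(C)C | intermediate
10 | sodium (2Z)-enolate of 9 | CCC/C=C\CC/C([O-])=C(\CC(=O)N1C(C)CCC1C)C(=O)OC(C)(C)C.[Na+] | intermediate
11 | tert-butyl (2Z,6Z)-2-[2-(trans-2,5-dimethylpyrrolidin-1-yl)-2-oxoethyl]-3-{[(trifluoromethyl)sulfonyl]oxy}deca-2,6-dienoate | CCC/C=C\CC/C(OS(=O)(=O)C(F)(F)F)=C(\CC(=O)N1C(C)CCC1C)C(=O)OC(C)(C)C | intermediate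
12 | pent-1-yne | CCCC#C | starting material
13 | tert-butyl (2Z,6Z)-2-[2-(trans-2,5-dimethylpyrrolidin-1-yl)-2-oxoethyl]-3-(pent-1-yn-1-yl)deca-2,6-dienoate | CCC/C=C\CC/C(C#CCCC)=C(\CC(=O)N1C(C)CCC1C)C(=O)OC(C)(C)C | intermediate
14 | (2Z,6Z)-2-[2-(trans-2,5-dimethylpyrrolidin-1-yl)-2-oxoethyl]-3-(pent-1-yn-1-yl)deca-2,6-dienoic acid | CCC/C=C\CC/C(C#CCCC)=C(\CC(=O)N1C(C)CCC1C)C(=O)O | intermediate
15 | 2-{(5Z)-5-butylidene-4-[(3Z)-hept-3-en-1-yl]-2-oxo-2,5-dihydrofuran-3-yl}-1-(trans-2,5-dimethylpyrrolidin-1-yl)ethan-1-one | CCC/C=C1\OC(=O)C(CC(=O)N2C(C)CCC2C)=C1CC/C=C\CCC | intermediate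
16 | keteniminium triflate of 15 (amide CH2–C(=O)N converted into CH=C=N+ on the trans-2,5-dimethylpyrrolidinium nitrogen) | CCC/C=C1\OC(=O)C(C=C=[N+]2C(C)CCC2C)=C1CC/C=C\CCC.[O-]S(=O)(=O)C(F)(F)F | intermediate
17 | cyclobutaniminium triflate (18 with C3'=O replaced by C3'=N+ of the trans-2,5-dimethylpyrrolidinium; 6S,7R,8'R) | CCC/C=C1\OC(=O)C2=C1CC[C@H]1[C@@H](CCC)C(=[N+]3C(C)CCC3C)[C@@H]21.[O-]S(=O)(=O)C(F)(F)F | intermediate
18 | (6S,7R,8'R)-cyclobutanone: (Z)-3-butylidene-4,5,6,7-tetrahydrophthalide cis-fused at C6–C7 to the ring C6–C7–C3'(=O)–C8'(propyl), propyl syn to C5 | CCC/C=C1\OC(=O)C2=C1CC[C@H]1[C@@H](CCC)C(=O)[C@@H]21 | intermediate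
19 | methyl 2-iodobenzoate | COC(=O)c1ccccc1I | starting material
20 | [2-(methoxycarbonyl)phenyl]magnesium chloride | COC(=O)c1ccccc1[Mg]Cl | intermediate
21 | methyl 2-[(3'R)-3'-hydroxy…]benzoate: 18 with C3' carrying OH (syn to the six-membered ring) and the 2-(methoxycarbonyl)phenyl group (anti); formed as its magnesium alkoxide | CCC/C=C1\OC(=O)C2=C1CC[C@H]1[C@@H](CCC)[C@@](c3ccccc3C(=O)OC)(O)[C@@H]21 | intermediate
22 | CNP0248594.2, (3Z,6S,7R,3'R,8'R) | CCC/C=C1\OC(=O)C2=C1CC[C@H]1[C@@H](CCC)[C@@]3(OC(=O)c4ccccc43)[C@@H]21 | target

## Step count and risk

Total step count: 9. Longest linear sequence: 8 steps (steps 1, 2, 4, 5, 6, 7, 8, 9; compounds 1 → 2 → 5 → 9 → 11 → 13 → 15 → 18 → 22). Step 3 is a one-step side branch.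

Least certain steps:

Step 8 (key step). The most likely failure is insufficient discrimination between the two approach trajectories by the auxiliary, which would lower the enantiomeric purity of 18. Lesser risks are partial addition in the crossed mode and epimerisation at C8' during iminium hydrolysis. The fallback replaces auxiliary control by resolution through covalent diastereomers; it sets out from 18 and comes back at 18. Ketalisation of scalemic 18 with (2R,3R)-butane-2,3-diol (PPTS, benzene, Dean–Stark) would give diastereomeric dioxolanes. The butane-2,3-diol ketal F1 of the wanted enantiomer would be separated by chromatography or crystallisation and hydrolysed (aq. HCl, THF) back to 18.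

Step 9. Deprotonation at the acidic allylic C7–H may compete with addition, the aryl nucleophile may attack the enol lactone, or the new alkoxide may take the acyl group of the enol lactone and open the butenolide. The fallback reverses the order of lactone construction (aryl first, butenolide last); it sets out from 13 and comes back at 22. 13 would be submitted directly to the conditions of step 8 to give, via keteniminium triflate F2 and cyclobutaniminium triflate F3, the tert-butyl ester cyclobutanone F4, in which C1 is still an ester and C3 still an alkyne carbon. Addition of 20 as in step 9 would give hydroxy ester F5 and, after lactonisation, spiro-phthalide ester F6. TFA would then free enynoic acid F7, and silver-catalysed 5-exo-dig lactonisation as in step 7 would close the butenolide last and give 22.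

Step 7. 6-endo-dig closure to a 2-pyranone may compete with the 5-exo-dig mode, or the amide oxygen may take part in the alkyne activation. The fallback introduces C3 as a ketone and forms the ylidene by dehydration, so that only a five-membered ring can form; it sets out from 11 and comes back at 15. Carbonylative Negishi coupling of 11 with butylzinc bromide (Pd(PPh3)4, CO 1 atm, THF) would give enone F8. TFA would cleave the tert-butyl ester, and the keto acid would be obtained as its ring tautomer, hydroxybutenolide F9. Acid-catalysed dehydration (p-TsOH cat., toluene, Dean–Stark) would give the thermodynamically preferred (Z)-ylidene 15.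

Step 1. Allylic transposition or Z-to-E isomerisation may occur during bromination or on storage of the allylic bromide. The fallback carries an alkyne and sets the Z alkene by semi-hydrogenation; it sets out from 3 and comes back at 5. Hex-2-yn-1-ol F10 would be converted (PBr3, Et2O) into 1-bromohex-2-yne F11. The dianion of 3 would be alkylated with it as in step 2 to give tert-butyl 3-oxodec-6-ynoate F12. Hydrogenation over Lindlar catalyst with quinoline would give 5.

## Further compounds

F1 | step 8 | (4R,5R)-4,5-dimethyl-1,3-dioxolane (butane-2,3-diol ketal) of 18 at C3' | CCC/C=C1\OC(=O)C2=C1CC[C@H]1[C@@H](CCC)C3(O[C@H](C)[C@@H](C)O3)[C@@H]21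
F2 | step 9 | keteniminium triflate of 13 (amide converted into CH=C=N+; tert-butyl ester and pentynyl group retained) | CCC/C=C\CC/C(C#CCCC)=C(\C=C=[N+]1C(C)CCC1C)C(=O)OC(C)(C)C.[O-]S(=O)(=O)C(F)(F)F
F3 | step 9 | cyclobutaniminium triflate (F4 with C=O replaced by C=N+ of the auxiliary) | CC(C)(C)OC(=O)C2=C(C#CCCC)CC[C@H]1[C@@H](CCC)C(=[N+]3C(C)CCC3C)[C@@H]21.[O-]S(=O)(=O)C(F)(F)F
F4 | step 9 | tert-butyl (1R,6S,7R)-8-oxo-3-(pent-1-yn-1-yl)-7-propylbicyclo[4.2.0]oct-2-ene-2-carboxylate | CC(C)(C)OC(=O)C2=C(C#CCCC)CC[C@H]1[C@@H](CCC)C(=O)[C@@H]21
F5 | step 9 | methyl 2-[(1R,6S,7R,8R)-2-(tert-butoxycarbonyl)-8-hydroxy-3-(pent-1-yn-1-yl)-7-propylbicyclo[4.2.0]oct-2-en-8-yl]benzoate | CC(C)(C)OC(=O)C2=C(C#CCCC)CC[C@H]1[C@@H](CCC)[C@@](c3ccccc3C(=O)OC)(O)[C@@H]21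
F6 | step 9 | spiro-phthalide tert-butyl ester (F5 after lactonisation of the C8 hydroxyl onto the benzoate) | CC(C)(C)OC(=O)C2=C(C#CCCC)CC[C@H]1[C@@H](CCC)[C@@]3(OC(=O)c4ccccc43)[C@@H]21
F7 | step 9 | spiro-phthalide enynoic acid (F6 with the tert-butyl ester cleaved) | OC(=O)C2=C(C#CCCC)CC[C@H]1[C@@H](CCC)[C@@]3(OC(=O)c4ccccc43)[C@@H]21
F8 | step 7 | tert-butyl (2Z,6Z)-2-[2-(trans-2,5-dimethylpyrrolidin-1-yl)-2-oxoethyl]-3-pentanoyldeca-2,6-dienoate | CCC/C=C\CC/C(C(=O)CCCC)=C(\CC(=O)N1C(C)CCC1C)C(=O)OC(C)(C)C
F9 | step 7 | 2-{5-butyl-4-[(3Z)-hept-3-en-1-yl]-5-hydroxy-2-oxo-2,5-dihydrofuran-3-yl}-1-(trans-2,5-dimethylpyrrolidin-1-yl)ethan-1-one (C-5 epimers) | CCCCC1(O)OC(=O)C(CC(=O)N2C(C)CCC2C)=C1CC/C=C\CCC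
F10 | step 1 | hex-2-yn-1-ol | CCCC#CCO
F11 | step 1 | 1-bromohex-2-yne | CCCC#CCBr
F12 | step 1 | tert-butyl 3-oxodec-6-ynoate | CCCC#CCCC(=O)CC(=O)OC(C)(C)C
A1 | alternative 1 | (Z)-ligustilide | CCC/C=C1\OC(=O)C2=C1CCC=C2
A2 | alternative 1 | (Z)-3-butylidenephthalide | CCC/C=C1\OC(=O)c2ccccc12
A3 | alternative 2 | propylketene (pent-1-en-1-one) | CCCC=C=O
A4 | alternative 2 | cyclohexa-1,3-diene | C1=CC=CCC1
A5 | alternative 2 | endo-8-propylbicyclo[4.2.0]oct-2-en-7-one (relative configuration of the target series) | C1CC=C[C@H]2[C@@H](CCC)C(=O)[C@@H]12
A6 | alternative 3 | tetraene: (Z)-5-butylidene-4-[(1Z,3E)-hepta-1,3-dienyl]-3-[(Z)-(3-oxo-2-benzofuran-1(3H)-ylidene)methyl]furan-2(5H)-one | CCC/C=C1\OC(=O)C(/C=C2\OC(=O)c3ccccc32)=C1/C=C\C=C\CCC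
A7 | alternative 3 | 4,5-didehydro-22 (bicyclo[4.2.0]octadiene; relative configuration shown) | CCC/C=C1\OC(=O)C2=C1C=C[C@H]1[C@@H](CCC)[C@@]3(OC(=O)c4ccccc43)[C@@H]21
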